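Locants used throughout: O1–C2(=O)–C3=C4–C5 in each butenolide (primes for ring B), C5–C6–C6'–C5' in the four-membered ring, C1'' for the carbinol carbon of a side chain. Compound numbers are those of the list after the steps.

## Analysis of the target

- Compound 19 is a 1,7-dioxadispiro[4.0.4.2]dodeca-3,9-diene-2,8-dione. Two adjacent carbons of a cyclobutane (C5, C5') are each the spiro γ-carbon of a 4-bromo-3-(1-acetoxybutyl)butenolide, and the other two (C6, C6') each carry a bromine.
- The ring stereocentres are 5S,5'S,6R,6'R. O1 and O1' are trans, the two cyclobutane bromines are trans, and each of them is anti to the vicinal C–O bond and therefore cis to the neighbouring C4. The core has a twofold axis.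
- The carbinol centres are (S) in one side chain and (R) in the other, so the molecule as a whole has no symmetry although its halves have the same constitution.
- Sensitive groups are the allylic acetates α to the lactone carbonyl (any C3 enolate or C5 dienolate expels acetate, and nucleophiles add at C4 with loss of acetate), the β-bromobutenolides, the vicinal dibromide and the strained ring with two adjacent quaternary C–O centres.
- The synthesis is hard for two reasons. The two vicinal oxygenated spiro centres need a defined absolute configuration next to side chains that are mirror images of each other. The bromine on C6 and the bromine on C4 end up about 3 Å apart, so the order in which they are introduced decides whether the right diastereomer can form.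
- The strategy rests on one feature: C5 and C5', with their trans oxygens, are the two ends of a C5=C5' double bond. The bifuranylidenedione 14 with one (S) and one (R) side chain has a centre of inversion and is meso, so adding a two-carbon unit across C5=C5' builds the ring and desymmetrises in one step.

## Retrosynthetic reasoning

**19 to 17 (through 18).** The vinylic C4–Br and C4'–Br bonds are cut first, so they are formed last. They cannot be present earlier: a substituent larger than hydrogen on C4 lies under the neighbouring cyclobutane carbon and would send the bromide of step 10 to the other carbon. They cannot be introduced by a nucleophile either, because every C3 enolate expels the C1'' acetate. What is left is electrophilic addition across C3=C4 (18) and loss of HBr. In 18 the hydrogen on C4 is syn to the bromine on C3, and an amine base would remove the anti hydrogen on C1'' instead. The forward step therefore has to convert this syn relation into an anti one, and the neighbouring acetate is used for that.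

**17 to 16.** The C6–Br and C6'–Br bonds are cut to a cyclobutene. This is done while C4 still bears hydrogen: the strained alkene is then the only reactive one, and the small, positively polarised C4–H lets bromide enter anti to the vicinal C–O bond. The forward reaction must be an anti addition with that regiochemistry of opening.

**16 to 14 and 15.** C5–C6 and C5'–C6' are cut, which opens the four-membered ring and turns the two quaternary centres into a tetrasubstituted alkene. This is the place to cut because both difficult centres vanish at once and 14 is achiral, so the absolute configuration is asked of one catalyst-controlled event. The forward reaction has to add 15 to the excited alkene with face selection and close the ring with O1 and O1' trans.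

**14 to 12 (through 13).** The C5=C5' double bond is traced back to a C5–C5' single bond. The forward step is a dehydrogenation, and it must avoid a carbanion at C5, which would expel the neighbouring lactone oxygen.

**12 to 11 to 9 and 10.** The C5–C5' bond is cut between an electrophilic half 9 and a nucleophilic half 10. A cross-coupling of one (R) and one (S) half is the only way to obtain the heterochiral, meso pairing without a statistical mixture. The nucleophilic half carries a silyl ether instead of the acetate, because an acetate on C1'' of an electron-rich furan would be lost; 11 to 12 restores the acetate.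

**9 and 10 to 7 and 8 to 6.** Both halves come from one racemate. A resolution of 6 supplies the two enantiomers in the equal amounts that the meso compound needs, so nothing is discarded.

**6 to 4 (through 5) to 1 and 2.** The C3–C1'' bond is cut. The β-substituted lactone 1 is a poor partner for a direct amine-catalysed coupling with 2, so the bond is made by conjugate addition of a thiolate, aldol reaction of the resulting enolate and later elimination.

## Alternatives that were turned down

**Alternative 1: double bromo-aldol and lactonisation.**
- Disconnection: in the diol A1 (19 without its acetyl groups) each butenolide is cut at C3–C1'', C4–Br and O1–C2. This leads to 2 and the bis(alkynoate) diol A2, a trans-3,4-dibromocyclobutane-1,2-diol with a propiolate ester on each carbinol carbon.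
- Forward key step: a bromide-transferring Lewis acid adds bromide to the β-carbon of both ynoates, the two metal allenolates add to 2, and the tertiary hydroxyls close the lactones.
- For: six bonds form in one flask without photochemistry. The vinylic bromines arise in the ring-forming event. On this point the alternative is stronger than the chosen route, whose late C4 bromination (steps 11 and 12) is its weakest part after the key step. The four ring stereocentres are also settled in A2 before any acetate exists.
- Against: both carbinol centres form in the key step without control, while A1 needs one (S) and one (R) on a core with a twofold axis. That is the statistical half at best, next to two diastereomers that differ only at remote centres. Lactonisation needs the C5 oxygen and the ester cis across C3=C4, and halo-aldol additions to ynoates do not fix that geometry reliably. A2 is a vicinal bis-propargylic diol beside a vicinal dibromide on a four-membered ring, and it would itself need an enantioselective synthesis.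
- Comparison: the chosen route pays for its late bromination but controls the side-chain pairing exactly, through a resolved monomer and a cross-coupling.

**Alternative 2: double oxygen insertion into dispiro cyclobutenones.**
- Disconnection: O1–C5 and O1'–C5' of the bis(4-ethoxybutenolide) A3 are cut. The precursor is A4, in which two 3-ethoxycyclobutenones are spiro-fused to adjacent carbons of a cyclobutene.
- Forward key step: a peracid adds to each ketone and the quaternary spiro carbon migrates to oxygen (Baeyer–Villiger), which expands both four-membered rings to butenolides.
- For: the migration proceeds with retention, so the spiro configuration is copied from the carbon skeleton as a rule and not as a selectivity. In that respect it is more reliable than a photochemical face selection. Strain release also helps the insertion.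
- Against: A4 (three four-membered rings joined at two adjacent quaternary centres, trans and enantiopure) is at least as hard to make as 19. The cyclobutene can be epoxidised by the peracid. The ethoxy groups must later become bromines through 3-(1-acetoxyalkyl)tetronic acids, which lose acetic acid easily.
- Comparison: the chosen route reaches its achiral key substrate in eight steps from 1 and 2 and leaves C4 as C–H until the end.

**Alternative 3: bromolactonisation of a bis(allenoic acid).**
- Disconnection: O1–C5, O1'–C5' and both C4–Br bonds of the bis(silyl ether) A5 are cut. The precursor is A6, a trans-3,4-dibromocyclobutane whose other two ring carbons are the termini of two allenoic acids.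
- Forward key step: an electrophilic bromine source brominates the central allene carbons while each carboxyl oxygen attacks the ring terminus, closing both butenolides anti across one allene π bond.
- For: the reaction type is well established for simple allenoic acids. It delivers lactone, spiro C–O bond and C4–Br together, with the C6 bromines already in place. It therefore avoids both late brominations of the chosen route and is stronger on that point.
- Against: A6 holds two exocyclic allenes on adjacent carbons of a four-membered ring, a strained, s-cis-locked bis-allene prone to cyclisation. Each allene is a stereogenic axis that must be set in addition to C6, C6' and the carbinol centres, so the stereochemical problem is moved and multiplied. The oxygen has to attack a fully substituted ring carbon next to a secondary bromide that can eliminate.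
- Comparison: the chosen route asks for one catalyst-controlled face selection on 14 and otherwise uses stable, known intermediates.

Key step: step 9

Remark 1: the lipase is taken to acylate the (R)-alcohol faster; if the opposite preference is found, the two halves simply exchange roles, because 14 is meso.
Remark 2: which antipode of the oxazaborolidine gives 16 and not its enantiomer has to be established; whichever delivers 16 is taken, and both antipodes are accessible.

## Route

Step 1
Reactants: 1 furan-2(5H)-one; 2 butanal
Product: 4 3-(1-hydroxybutyl)-4-(phenylsulfanyl)dihydrofuran-2(3H)-one (racemic; diastereomer mixture), via aluminium enolate 3 (not isolated)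
Conditions: Me3Al, PhSH, CH2Cl2, 0 °C; 1, THF, −78 °C; then 2, −78 °C; aq. HCl
Reagents that add atoms: dimethylaluminium benzenethiolate (made in the flask from Me3Al and PhSH), C[Al](C)Sc1ccccc1
Why: Conjugate addition of the aluminium thiolate to the butenolide gives an aluminium enolate that is trapped by the aldehyde at C3 (tandem Michael–aldol reaction), which forms the C3–C1'' bond that a direct Morita–Baylis–Hillman reaction of this β-substituted lactone would form only sluggishly. The stereocentres are not controlled: two are removed in step 2 and C1'' is wanted racemic.

Step 2
Reactants: 4 3-(1-hydroxybutyl)-4-(phenylsulfanyl)dihydrofuran-2(3H)-one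
Product: 6 rac-3-(1-hydroxybutyl)furan-2(5H)-one, via sulfoxide 5 (not isolated)
Conditions: mCPBA (1 equiv), CH2Cl2, −78 °C; then toluene, CaCO3, 100 °C
Reagents that add atoms: none
Why: Oxidation to the sulfoxide and thermal syn elimination of benzenesulfenic acid toward the acidic C3–H (cis to sulfur after the trans-selective aldol step) restore the C3=C4 double bond, so that 6 is the formal Morita–Baylis–Hillman adduct of 1 and 2.

Step 3
Reactants: 6 rac-3-(1-hydroxybutyl)furan-2(5H)-one
Product: 7 (1R)-1-(2-oxo-2,5-dihydrofuran-3-yl)butyl acetate; 8 3-[(1S)-1-hydroxybutyl]furan-2(5H)-one (unreacted enantiomer)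
Conditions: Burkholderia cepacia lipase (immobilised), vinyl acetate, MTBE, 30 °C, to about half conversion
Reagents that add atoms: vinyl acetate, C=COC(C)=O
Why: Lipase-catalysed kinetic resolution by irreversible acyl transfer; by the usual size rule for secondary alcohols (butenolide ring large, propyl medium) the (R)-alcohol should be acetylated faster, so one operation gives both halves, one of them already as its acetate. No stereocentre is formed; the two enantiomers are separated as acetate and alcohol.

Step 4
Reactants: 7 (1R)-1-(2-oxo-2,5-dihydrofuran-3-yl)butyl acetate
Product: 9 (1R)-1-(5-bromo-2-oxo-2,5-dihydrofuran-3-yl)butyl acetate (both C5 epimers)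
Conditions: NBS (1.05 equiv), AIBN (cat.), PhCF3, 85 °C
Reagents that add atoms: N-bromosuccinimide, O=C1CCC(=O)N1Br
Why: Wohl–Ziegler bromination: the C5–H bonds are allylic and α to the ring oxygen and give a radical delocalised over C5, C3 and the carbonyl oxygen, so they should be abstracted in preference to the acetoxy-bearing C1''–H. The new C5 centre forms as both epimers, which does not matter because C5 becomes sp2 in step 8.

Step 5
Reactants: 8 3-[(1S)-1-hydroxybutyl]furan-2(5H)-one
Product: 10 2-(tert-butyldimethylsilyloxy)-3-[(1S)-1-(tert-butyldimethylsilyloxy)butyl]furan
Conditions: TBSOTf (2.3 equiv), Et3N (3.5 equiv), CH2Cl2, 0 °C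
Reagents that add atoms: tert-butyldimethylsilyl trifluoromethanesulfonate, CC(C)(C)[Si](C)(C)OS(=O)(=O)C(F)(F)F
Why: Silyl triflate and amine silylate the alcohol and convert the butenolide into its 2-silyloxyfuran (O-silylation, then loss of a C5 proton). The carbinol oxygen travels as a silyl ether in this half because an acetate on C1'' of an electron-rich silyloxyfuran would be expelled by vinylogous β-elimination.

Step 6
Reactants: 9 (1R)-1-(5-bromo-2-oxo-2,5-dihydrofuran-3-yl)butyl acetate; 10 2-(tert-butyldimethylsilyloxy)-3-[(1S)-1-(tert-butyldimethylsilyloxy)butyl]furan
Product: 11 3-[(1R)-1-acetoxybutyl]-3'-[(1S)-1-(tert-butyldimethylsilyloxy)butyl]-5,5'-bi(furan-2(5H)-one) (C5/C5' diastereomers)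
Conditions: CF3CO2Ag (1.2 equiv), CH2Cl2, −78 → −20 °C
Reagents that add atoms: none
Why: Silver-promoted vinylogous Mukaiyama-type alkylation: Ag+ abstracts the C5 bromide of 9 and the silyloxyfuran attacks through C5 because C3 is substituted, which forms the C5–C5' bond between one (R) and one (S) half. Both new centres form unselectively and are removed in step 8.

Step 7
Reactants: 11 3-[(1R)-1-acetoxybutyl]-3'-[(1S)-1-(tert-butyldimethylsilyloxy)butyl]-5,5'-bi(furan-2(5H)-one)
Product: 12 3-[(1R)-1-acetoxybutyl]-3'-[(1S)-1-acetoxybutyl]-5,5'-bi(furan-2(5H)-one) (C5/C5' diastereomers)
Conditions: Ac2O, Sc(OTf)3 (5 mol%), MeCN, 0 °C → rt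
Reagents that add atoms: acetic anhydride, CC(=O)OC(C)=O
Why: Lewis-acid-catalysed direct acetolysis of the silyl ether (O-acylation of the ether oxygen, loss of the silyl group) with retention at C1'', since its C–O bond is not broken. Acidic conditions are chosen because a base would deprotonate C5–H and expel the neighbouring lactone oxygen or the C1'' acetate.

Step 8
Reactants: 12 3-[(1R)-1-acetoxybutyl]-3'-[(1S)-1-acetoxybutyl]-5,5'-bi(furan-2(5H)-one)
Product: 14 meso-(E)-3-[(1S)-1-acetoxybutyl]-3'-[(1R)-1-acetoxybutyl]-5,5'-bifuranylidene-2,2'-dione, via tertiary 5-bromide 13 (not isolated)
Conditions: NBS (1.0 equiv), AIBN (cat.), PhCF3, 85 °C; then 2,6-lutidine, CH2Cl2, 0 °C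
Reagents that add atoms: none
Why: Wohl–Ziegler bromination of one tertiary C5–H and loss of HBr across C5–C5' (ionisation of the tertiary α-oxy allylic bromide, proton taken by the weak base) dehydrogenate the bis-lactone without a C5 carbanion. The (E) isomer, with the ring oxygens anti, should be the thermodynamically favoured one, and with one (S) and one (R) side chain it has a centre of inversion and is achiral.

Step 9
Reactants: 14 meso-(E)-3-[(1S)-1-acetoxybutyl]-3'-[(1R)-1-acetoxybutyl]-5,5'-bifuranylidene-2,2'-dione; 15 acetylene
Product: 16 (5S,5'S)-3-[(1S)-1-acetoxybutyl]-9-[(1R)-1-acetoxybutyl]-1,7-dioxadispiro[4.0.4.2]dodeca-3,9,11-triene-2,8-dione (dispiro cyclobutene, O1 and O1' trans)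
Conditions: 15 (saturated solution), oxazaborolidine [from α,α-bis(3,5-dimethylphenyl)prolinol and 2,4,6-trifluorophenylboronic acid]·AlBr3 (50 mol%, antipode giving 5S,5'S), CH2Cl2, −75 °C, hν (405 nm LED)
Reagents that add atoms: none
Why: Proposed new method: the Lewis acid bound to a lactone carbonyl shifts the absorption of 14 to longer wavelength, so light at the red edge excites mainly the complex, which after intersystem crossing relaxes by twisting about C5=C5' into two 2-oxofuranyl radicals with spin at C5 and C5'; one adds to 15 (C5–C6), and after spin inversion the vinyl radical at C6' combines with the oxofuranyl radical at C5' (C5'–C6'), so the cyclobutene closes by collapse of a triplet-derived 1,4-biradical. The closest known reaction types are the enantioselective [2+2] photocycloaddition of cyclic enones and coumarins with alkenes under AlBr3-activated oxazaborolidines, the photoaddition of acetylene to cyclic enones, and the head-to-head [2+2] dimerisation of 5-methylenebutenolide at its exocyclic double bond to the same dispiro skeleton. The configuration at C5 is set in the first bond formation by the catalyst, which shields one face of the lactone it is bound to; the two lactone carbonyls of the dione core are exchanged by a twofold axis perpendicular to the molecular plane, so binding at either one exposes the same face, and the side-chain centres only make the two complexes diastereomeric. The configuration at C5' is set in the ring closure relative to C5: the triplet has lost the (E) geometry, so the trans relation of O1 and O1' must come from the closure itself, where the arrangement with the two C–O dipoles and the two lactone rings anti is preferred, as in the dimer of 5-methylenebutenolide. The step needs enantioface selection on an achiral, centrosymmetric alkene (only the catalyst provides it, so uncomplexed 14 must not absorb), site selectivity for C5 over C3 in the radical addition (larger spin density at the oxygen-bearing carbon, C3 hindered by the side chain), and survival of the product, a cyclobutene with two allylic C–O bonds that can open thermally, which is why the solution is kept cold and taken into step 10 at once.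

Step 10
Reactants: 16 dispiro cyclobutene
Product: 17 (5S,5'S,6R,6'R)-6,6'-dibromide of 16 (dispiro cyclobutane, C4 and C4' still C–H)
Conditions: Br2 (1.0 equiv), CH2Cl2, −78 °C, dark (16 kept below −40 °C throughout)
Reagents that add atoms: bromine, BrBr
Why: Electrophilic anti addition through a bromonium ion; at −78 °C only the strained, non-conjugated cyclobutene should react, not the conjugated butenolide alkenes. The two faces of the cyclobutene are equivalent as far as the core is concerned, so the diastereomer is decided by which carbon bromide opens: entry at the carbon whose neighbour presents the small, positively polarised C4–H, and not the lone pairs of a lactone oxygen, puts each bromine anti to the vicinal C–O bond, as in 19.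

Step 11
Reactants: 17 (5S,5'S,6R,6'R)-6,6'-dibromide
Product: 18 3,3',4,4',6,6'-hexabromide (trans-3,4- and trans-3',4'-dibromides, mixture of trans isomers; C5, C5', C6, C6' as in 17)
Conditions: Br2 (excess), CH2Cl2, 25 °C, dark
Reagents that add atoms: bromine, BrBr
Why: Electrophilic anti addition of bromine to the α-substituted α,β-unsaturated lactones; it needs excess reagent and time because C4 is flanked by O1' and by the bromine on C6. Each ring gives a trans-3,4-dibromide, and all of these isomers converge in step 12.

Step 12
Reactants: 18 hexabromide
Product: 19 target, (5S,5'S,6R,6'R)-4,4',6,6'-tetrabromide with (1S)- and (1R)-1-acetoxybutyl groups at C3 and C3'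
Conditions: AgOTf (2.5 equiv), 2,6-di-tert-butyl-4-methylpyridine (3 equiv), CH2Cl2, −40 → 0 °C, dark
Reagents that add atoms: none
Why: Proposed new method: in each trans-dibromide the hydrogen on C4 is syn to the bromine on C3, so a direct anti elimination is impossible and an amine would remove the hydrogen on C1''; instead Ag+ abstracts the tertiary C3 bromide with participation of the vicinal acetate, whose carbonyl oxygen enters C3 with inversion to give a 1,3-dioxolan-2-ylium ion in which the C3–O bond is anti to the C4 hydrogen, and the hindered base removes that hydrogen, which re-forms C3=C4 with bromine on C4 and returns the acetate to C1'' without ever breaking the C1''–O bond, so the (S) and (R) centres are kept. The closest known reaction types are the silver-assisted formation of acyloxonium ions from vicinal halo esters (Woodward–Prévost and Koenigs–Knorr chemistry) and anti E2 elimination.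

## Compound list

1 | furan-2(5H)-one | O=C1OCC=C1 | starting material
2 | butanal | CCCC=O | starting material
3 | dimethylaluminium enolate of 4-(phenylsulfanyl)dihydrofuran-2(3H)-one | C[Al](C)OC1=CC(Sc2ccccc2)CO1 | intermediate (not isolated)
4 | 3-(1-hydroxybutyl)-4-(phenylsulfanyl)dihydrofuran-2(3H)-one, racemic diastereomer mixture | CCCC(O)C1C(Sc2ccccc2)COC1=O | intermediate
5 | 3-(1-hydroxybutyl)-4-(phenylsulfinyl)dihydrofuran-2(3H)-one | CCCC(O)C1C(S(=O)c2ccccc2)COC1=O | intermediate (not isolated)
6 | rac-3-(1-hydroxybutyl)furan-2(5H)-one | CCCC(O)C1=CCOC1=O | intermediate
7 | (1R)-1-(2-oxo-2,5-dihydrofuran-3-yl)butyl acetate | CCC[C@@H](OC(C)=O)C1=CCOC1=O | intermediate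
8 | 3-[(1S)-1-hydroxybutyl]furan-2(5H)-one | CCC[C@H](O)C1=CCOC1=O | intermediate
9 | (1R)-1-(5-bromo-2-oxo-2,5-dihydrofuran-3-yl)butyl acetate, both C5 epimers | CCC[C@@H](OC(C)=O)C1=CC(Br)OC1=O | intermediate
10 | 2-(tert-butyldimethylsilyloxy)-3-[(1S)-1-(tert-butyldimethylsilyloxy)butyl]furan | CCC[C@H](O[Si](C)(C)C(C)(C)C)c1ccoc1O[Si](C)(C)C(C)(C)C | intermediate
11 | 3-[(1R)-1-acetoxybutyl]-3'-[(1S)-1-(tert-butyldimethylsilyloxy)butyl]-5,5'-bi(furan-2(5H)-one), C5/C5' diastereomers | CCC[C@H](O[Si](C)(C)C(C)(C)C)C1=CC(OC1=O)C2OC(=O)C([C@@H](CCC)OC(C)=O)=C2 | intermediate
12 | 3-[(1R)-1-acetoxybutyl]-3'-[(1S)-1-acetoxybutyl]-5,5'-bi(furan-2(5H)-one), C5/C5' diastereomers | CCC[C@H](OC(C)=O)C1=CC(OC1=O)C2OC(=O)C([C@@H](CCC)OC(C)=O)=C2 | intermediate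
13 | 5-bromo derivative of 12 (tertiary bromide at one C5) | CCC[C@H](OC(C)=O)C1=CC(Br)(OC1=O)C2OC(=O)C([C@@H](CCC)OC(C)=O)=C2 | intermediate (not isolated)
14 | meso-(E)-3-[(1S)-1-acetoxybutyl]-3'-[(1R)-1-acetoxybutyl]-5,5'-bifuranylidene-2,2'-dione | CCC[C@H](OC(C)=O)C1=C/C(OC1=O)=C2\OC(=O)C([C@@H](CCC)OC(C)=O)=C2 | intermediate
15 | acetylene | C#C | starting material
16 | (5S,5'S)-dispiro cyclobutene bis(butenolide), C4 and C4' unbrominated | CCC[C@H](OC(C)=O)C1=C[C@@]2(OC1=O)C=C[C@@]21OC(=O)C([C@@H](CCC)OC(C)=O)=C1 | intermediate
17 | (5S,5'S,6R,6'R)-6,6'-dibromo dispiro cyclobutane bis(butenolide) | CCC[C@H](OC(C)=O)C1=C[C@@]2(OC1=O)[C@@H](Br)[C@H](Br)[C@@]21OC(=O)C([C@@H](CCC)OC(C)=O)=C1 | intermediate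
18 | 3,3',4,4',6,6'-hexabromo bis(lactone), trans-3,4- and trans-3',4'-dibromides | CCC[C@H](OC(C)=O)C1(Br)C(Br)[C@@]2(OC1=O)[C@@H](Br)[C@H](Br)[C@@]21OC(=O)C(Br)([C@@H](CCC)OC(C)=O)C1Br | intermediate
19 | CNP0266230.1, (5S,5'S,6R,6'R)-4,4',6,6'-tetrabromide | CCC[C@H](OC(C)=O)C1=C(Br)[C@@]2(OC1=O)[C@@H](Br)[C@H](Br)[C@@]21OC(=O)C([C@@H](CCC)OC(C)=O)=C1Br | target

## Step count and least certain steps

Total step count: 12. Longest linear sequence: 11 (steps 1, 2, 3, then 4 or 5, then 6 to 12).

**Step 9 (key step, proposed new method).**
- What may go wrong: the twisted triplet may decay (E/Z isomerisation) faster than it adds to 15, because a stabilised oxofuranyl radical has to create a vinyl radical. Face selection may be poor because uncomplexed 14 also absorbs and the acetate carbonyls compete for the Lewis acid.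
- Fallback: it sets out from 14 and 15 and comes back at 16. Compound 14 is irradiated at 405 nm with thioxanthen-9-one as triplet sensitiser in acetylene-saturated acetone/CH2Cl2 at −60 °C, without any Lewis acid. This is the sensitised [2+2] photocycloaddition of an alkyne to a conjugated lactone alkene. It should give 16 together with its mirror image, the enantiomeric cyclobutene F1. The two are separated by preparative chromatography on a chiral stationary phase with a cooled column. The absolute configuration then comes from separation and not from catalysis.

**Step 12 (proposed new method; it also depends on the slow addition of step 11).**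
- What may go wrong: ionisation may occur at the wrong bromide. Participation of the vicinal C4 bromine instead of the acetate would deliver the acyloxonium ion with the C3–O bond syn to the C4 hydrogen, which cannot eliminate. Silver may also attack the cyclobutane dibromide.
- Fallback: it uses known selenium chemistry, sets out from 17 and comes back at 19, replacing steps 11 and 12. PhSeBr is added anti across both C3=C4 bonds (selenium to C3, bromide to C4) to give the bis(3-phenylselanyl-4-bromo) lactone F2. Oxidation with O3 at −78 °C gives the bis-selenoxide F3. On warming it undergoes the pericyclic syn elimination, for which the C4 hydrogen is the cis hydrogen, while the alternative hydrogen sits on the acetoxy-bearing C1'', toward which selenoxide eliminations are reluctant.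

**Step 10.**
- What may go wrong: bromide may open the bromonium ion at the other carbon, which gives the diastereomer with both bromines syn to the vicinal C–O bonds.
- Fallback: it sets out from the product mixture of step 10 and comes back at 17. The mixture of 17 and its (5S,5'S,6S,6'S) diastereomer F4 is warmed in MeNO2 or MeCN at 40–60 °C without added nucleophile. trans-Vicinal dibromides interconvert through bromonium–bromide ion pairs, so the ratio moves to the thermodynamic one, which should favour 17 with its opposed C–Br and C–O dipoles. This is thermodynamic control in place of kinetic control.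

**Step 8.**
- What may go wrong: radical bromination on the dimer may be unselective (attack at C1''–H, double bromination).
- Fallback: it sets out from 7 and 10 and comes back at 14, replacing steps 4, 6, 7 and 8. Compound 7 is brominated twice with NBS to the (1R)-1-(5,5-dibromo-2-oxo-2,5-dihydrofuran-3-yl)butyl acetate F5. Coupling with 10 and CF3CO2Ag (2.2 equiv) in the presence of 2,6-di-tert-butyl-4-methylpyridine gives the tertiary bromide F6. F6 loses bromide to the second silver ion and a proton from C5', giving the mixed acetate/silyl ether (E)-bifuranylidenedione F7. The conditions of step 7 convert F7 into 14. The unsaturation then comes from the oxidation level of the electrophile and no C–H bromination of the dimer is needed.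

**Step 6.**
- What may go wrong: ionisation of the bromide 9 by silver may be slow, or the silyloxyfuran may be destroyed by acid before it couples.
- Fallback: it sets out from 9 and 10 and comes back at 11. The coupling is run as a photoredox radical alkylation (tris(2-phenylpyridinato)iridium, Ir(ppy)3, 1 mol%, blue LED, MeCN, rt). The excited catalyst reduces the C5–Br bond of 9, the oxofuranyl radical adds to C5 of 10, and the adduct radical is oxidised and desilylated to 11. This is a radical instead of a cationic pathway and makes no compound beyond the list (F0).

**Step 3.**
- What may go wrong: the lipase may discriminate poorly between a propyl group and the ring, which would leave each half contaminated by its enantiomer and 14 by its chiral diastereomers.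
- Fallback: it sets out from 6 and comes back at 7 and 8. Racemic 6 is separated by preparative supercritical-fluid chromatography on a chiral stationary phase into 8 and the (R)-alcohol F8. F8 is acetylated (Ac2O, Sc(OTf)3 cat., MeCN, 0 °C) to 7.

## Further compounds

F1 | step 9 | enantiomer of 16, (5R,5'R)-dispiro cyclobutene | CCC[C@@H](OC(C)=O)C1=C[C@]2(OC1=O)C=C[C@]21OC(=O)C([C@H](CCC)OC(C)=O)=C1
F2 | step 12 | bis(3-phenylselanyl-4-bromo) adduct of 17 | CCC[C@H](OC(C)=O)C1([Se]c2ccccc2)C(Br)[C@@]3(OC1=O)[C@@H](Br)[C@H](Br)[C@@]34OC(=O)C([Se]c5ccccc5)([C@@H](CCC)OC(C)=O)C4Br
F3 | step 12 | bis-selenoxide of F2 | CCC[C@H](OC(C)=O)C1([Se](=O)c2ccccc2)C(Br)[C@@]3(OC1=O)[C@@H](Br)[C@H](Br)[C@@]34OC(=O)C([Se](=O)c5ccccc5)([C@@H](CCC)OC(C)=O)C4Br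
F4 | step 10 | (5S,5'S,6S,6'S) diastereomer of 17 | CCC[C@H](OC(C)=O)C1=C[C@@]2(OC1=O)[C@H](Br)[C@@H](Br)[C@@]21OC(=O)C([C@@H](CCC)OC(C)=O)=C1
F5 | step 8 | (1R)-1-(5,5-dibromo-2-oxo-2,5-dihydrofuran-3-yl)butyl acetate | CCC[C@@H](OC(C)=O)C1=CC(Br)(Br)OC1=O
F6 | step 8 | 5-bromo-3-[(1R)-1-acetoxybutyl]-3'-[(1S)-1-(tert-butyldimethylsilyloxy)butyl]-5,5'-bi(furan-2(5H)-one) | CCC[C@H](O[Si](C)(C)C(C)(C)C)C1=CC(OC1=O)C2(Br)OC(=O)C([C@@H](CCC)OC(C)=O)=C2
F7 | step 8 | (E)-3-[(1S)-1-(tert-butyldimethylsilyloxy)butyl]-3'-[(1R)-1-acetoxybutyl]-5,5'-bifuranylidene-2,2'-dione | CCC[C@H](O[Si](C)(C)C(C)(C)C)C1=C/C(OC1=O)=C2\OC(=O)C([C@@H](CCC)OC(C)=O)=C2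
F0 | step 6 | none | none
F8 | step 3 | 3-[(1R)-1-hydroxybutyl]furan-2(5H)-one | CCC[C@@H](O)C1=CCOC1=O
A1 | alternative 1 | (S,R)-diol, 19 without its two acetyl groups | CCC[C@H](O)C1=C(Br)[C@@]2(OC1=O)[C@@H](Br)[C@H](Br)[C@@]21OC(=O)C([C@@H](CCC)O)=C1Br
A2 | alternative 1 | diethyl 3,3'-(trans-3,4-dibromo-1,2-dihydroxycyclobutane-1,2-diyl)dipropiolate, hydroxyls trans | CCOC(=O)C#C[C@@]1(O)[C@@H](Br)[C@H](Br)[C@]1(O)C#CC(=O)OCC
A3 | alternative 2 | dispiro cyclobutene bis(4-ethoxybutenolide) | CCC[C@H](OC(C)=O)C1=C(OCC)[C@@]2(OC1=O)C=C[C@@]21OC(=O)C([C@@H](CCC)OC(C)=O)=C1OCC
A4 | alternative 2 | dispiro cyclobutene bis(3-ethoxycyclobut-2-enone) | CCC[C@H](OC(C)=O)C1=C(OCC)[C@@]2(C1=O)C=C[C@@]21C(=O)C([C@@H](CCC)OC(C)=O)=C1OCC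
A5 | alternative 3 | bis(tert-butyldimethylsilyl) ether of A1 | CCC[C@H](O[Si](C)(C)C(C)(C)C)C1=C(Br)[C@@]2(OC1=O)[C@@H](Br)[C@H](Br)[C@@]21OC(=O)C([C@@H](CCC)O[Si](C)(C)C(C)(C)C)=C1Br
A6 | alternative 3 | bis(allenoic acid) on a trans-3,4-dibromocyclobutane-1,2-diylidene core (allene axes not encoded) | CCC[C@H](O[Si](C)(C)C(C)(C)C)C(C(=O)O)=C=C1[C@@H](Br)[C@H](Br)C1=C=C(C(=O)O)[C@@H](CCC)O[Si](C)(C)C(C)(C)C
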